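Ring B: C1 ketone, C2 bridge carbon, C3, C4 quaternary, C5, C6 methyl-bearing. C4 lies between oxygenated C3 and C5 and bears isobutyryl and prenyl, which marks it as the alpha-carbon of a prenylated isobutyrylacetate; the plan cuts C4–C5 and C2–C3. In one flask, cinchona-catalysed Michael addition to methyl vinyl ketone forms C4–C5 and sets C4, then Claisen attack of the methyl ketone enolate on the ester forms C2–C3 and closes ring B. The precursor is the racemic 2,2,2-trifluoroethyl ester, chosen for C–H acidity and clean acyl transfer. Ester carbon becomes C3, enone terminus C5, so C6 methylation, C5 oxidation and C2 coupling to ring A keep the configuration.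

Key step: step 4

Assumption: the quinidine-derived catalyst is taken to give (S)-10; if correlation shows the opposite sense, its quinine-derived pseudoenantiomer is used and nothing else changes.
Remark: di- and triketones are drawn as one tautomer. The R/S label at C4 switches along the route only through CIP ranking; the spatial arrangement stays the same. Prenyl = 3-methylbut-2-en-1-yl, isobutyryl = 2-methylpropanoyl, and ring B numbering is used in all names.

Step 1
Reactants: 1 Meldrum's acid (2,2-dimethyl-1,3-dioxane-4,6-dione); 2 isobutyryl chloride
Product: 3 5-(1-hydroxy-2-methylpropylidene)-2,2-dimethyl-1,3-dioxane-4,6-dione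
Conditions: pyridine (2.2 equiv), CH2Cl2, 0 °C to rt; 1 M HCl wash
Reagents that add atoms: none
Why: C-acylation of Meldrum's acid by an acid chloride under pyridine is a standard entry to beta-keto ester equivalents and stops at the stable enol 3.

Step 2
Reactants: 3 acyl Meldrum's acid; 4 2,2,2-trifluoroethanol
Product: 6 2,2,2-trifluoroethyl 4-methyl-3-oxopentanoate, via isobutyrylketene 5 (not isolated)
Conditions: 4 (3 equiv), PhMe, 85 °C
Reagents that add atoms: none
Why: Thermal cycloreversion of an acyl Meldrum's acid releases acetone and CO2 and gives an acylketene that even weakly nucleophilic alcohols trap, which is the established route to beta-keto esters of alcohols unsuited to transesterification.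

Step 3
Reactants: 6 trifluoroethyl 4-methyl-3-oxopentanoate; 7 prenyl bromide
Product: 8 2,2,2-trifluoroethyl 2-isobutyryl-5-methylhex-4-enoate (racemic)
Conditions: K2CO3, acetone, rt
Reagents that add atoms: none
Why: This is acetoacetic-ester-type mono-C-alkylation of a beta-keto ester with an allylic bromide under carbonate base, in which one equivalent of 7 and the lower acidity of the branched product limit double alkylation and the racemic centre is erased in step 4.

Step 4
Reactants: 8 racemic prenylated keto ester; 9 methyl vinyl ketone
Product: 11 (4R)-4-isobutyryl-4-prenylcyclohexane-1,3-dione, via (S)-Michael adduct 10 (not isolated)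
Conditions: 9 (1.5 equiv), 9-O-(phenanthren-9-yl)cupreidine (10 mol%), CH2Cl2, rt; volatiles and excess 9 removed in vacuo; THF, cannulated into LiN(SiMe3)2 (2.5 equiv), −78 to 0 °C; 1 M HCl
Reagents that add atoms: none
Why: Bifunctional catalysis operates here: the quinuclidine nitrogen turns 8 into a chiral ammonium enolate, the phenolic 6'-OH holds 9 by a hydrogen bond, and bond formation inside this organised ion pair takes place on one enolate face, giving C4–C5 and the quaternary centre of 10 (known organocatalytic Michael addition of alpha-substituted beta-keto esters to enones). Excess 9 is stripped off so that the later dione enolate finds no acceptor, and inverse addition to LiN(SiMe3)2 at −78 °C deprotonates the unhindered CH3 of the methyl ketone rather than the internal CH2, whose enolate could expel the keto ester by retro-Michael reaction. That enolate attacks the ester carbonyl in a 6-(enolexo)-exo-trig Claisen closure with loss of trifluoroethoxide, forming C2–C3 and ring B as in the classical Michael–Claisen synthesis of cyclohexane-1,3-diones. C4, the only stereocentre, is set by the catalyst alone; it is quaternary, and because the ester carbon ends as C3 and the enone terminus as C5, (S)-10 maps onto (R)-11 with no pathway for epimerisation. The chemoselectivity needed is acyl substitution at the ester instead of aldol addition to the isobutyryl ketone, and the substrate secures it: the fluorinated ester is the stronger electrophile with the better leaving group, the ketone is shielded by isopropyl and C4, and an aldolate can revert; the same ester raises the C–H acidity of 8 for the amine-base step and releases an alkoxide too feeble to deacylate unreacted 10. The second equivalent of base converts 11 at once into its delocalised enolate, so the closure cannot run backwards and the non-enolisable C3/isobutyryl diketone unit is not exposed to nucleophilic C–C cleavage.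

Step 5
Reactants: 11 (4R)-dione
Product: 12 (4R)-4-isobutyryl-3-methoxy-4-prenylcyclohex-2-en-1-one
Conditions: Me3SiCHN2 (1.2 equiv), PhMe–MeOH, 0 °C; chromatography
Reagents that add atoms: (trimethylsilyl)diazomethane, C[Si](C)(C)C=[N+]=[N-]
Why: Diazoalkane O-methylation of a cyclic 1,3-dione enol is routine and leaves ketone and alkene untouched; since both enol oxygens can react, the C3–OMe isomer 12, in which C1 stays a ketone whose only enolisable neighbour is C6, is separated by chromatography from the C1–OMe isomer F5, which dilute aqueous acid returns to 11 for another pass.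

Step 6
Reactants: 12 C3 methyl enol ether
Product: 13 (4S,6RS)-4-isobutyryl-3-methoxy-6-methyl-4-prenylcyclohex-2-en-1-one
Conditions: LiN(iPr)2 (1.1 equiv), THF, −78 °C; MeI, −78 to −30 °C
Reagents that add atoms: iodomethane, CI
Why: This is a Stork–Danheiser kinetic alpha'-alkylation of a vinylogous ester: in neutral 12 the two C6 protons are the most accessible acidic sites (C4 is quaternary, and enolising the isobutyryl methine would build a tetrasubstituted enolate strained against C4), so LiN(iPr)2 and MeI place the methyl group on C6, whose new centre is a mixture that step 7 erases.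

Step 7
Reactants: 13 C6-methyl vinylogous ester
Product: 15 (4S)-4-isobutyryl-3-methoxy-6-methyl-4-prenylcyclohexa-2,5-dien-1-one, via trimethylsilyl dienol ether 14 (not isolated)
Conditions: Me3SiOSO2CF3 (1.2 equiv), Et3N, CH2Cl2, 0 °C; pentane filtration, solvent switch; Pd(OAc)2 (1.05 equiv), MeCN, rt
Reagents that add atoms: trimethylsilyl trifluoromethanesulfonate, C[Si](C)(C)OS(=O)(=O)C(F)(F)F (silyl group of 14 only)
Why: Soft enolisation is followed by Saegusa–Ito dehydrogenation: the silyl triflate binds the strongly Lewis-basic vinylogous ester oxygen rather than the crowded isobutyryl ketone, Et3N removes the C6 proton, and divalent palladium then attacks C6 of 14 and eliminates a C5 hydride to give the endocyclic C5=C6 enone, the ligand-free metal released at room temperature being harmless to the prenyl group.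

Step 8
Reactants: 15 cross-conjugated dienone
Product: 17 (4S)-5-hydroxy-4-isobutyryl-3-methoxy-6-methyl-4-prenylcyclohex-2-en-1-one (mixture at C5 and C6), via C5 pinacol boronate 16 (not isolated)
Conditions: B2pin2 (1.2 equiv), CuCl (10 mol%), DPEphos (10 mol%), NaOtBu (15 mol%), MeOH (2 equiv), THF, rt; then NaBO3·4H2O, THF–H2O, 0 °C
Reagents that add atoms: bis(pinacolato)diboron, CC1(C)OB(OC1(C)C)B1OC(C)(C)C(C)(C)O1 (boryl group of 16); sodium perborate, [Na+].[Na+].O[B-]1(O)OO[B-](O)(O)OO1 (C5 oxygen of 17)
Why: Copper-catalysed conjugate borylation followed by boronate oxidation is well known for cyclic enones: the soft boryl-copper species adds to C5, the only beta-carbon that is neither blocked nor deactivated by OMe, ignores the unactivated prenyl alkene, works with only catalytic alkoxide so that the cleavable C4 acyl group is spared, and cold perborate then exchanges boron for oxygen, the C5 and C6 centres being mixtures of no consequence.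

Step 9
Reactants: 17 beta-hydroxy ketone
Product: 18 (4S)-5-hydroxy-4-isobutyryl-3-methoxy-6-methyl-4-prenylcyclohexa-2,5-dien-1-one (C5 enol of the beta-diketone)
Conditions: Dess–Martin periodinane (1.2 equiv), CH2Cl2, 0 °C to rt
Reagents that add atoms: none
Why: Dess–Martin oxidation takes a beta-hydroxy ketone to the beta-diketone under non-basic conditions, so that no C5 alkoxide able to trigger retro-aldol cleavage of C4–C5 is formed, and the C6 centre disappears on enolisation.

Step 10
Reactants: 18 trione 3-O-methyl ether
Product: 19 (4R)-3,5-dihydroxy-4-isobutyryl-6-methyl-4-prenylcyclohexa-2,5-dien-1-one (ring B trione, dienol tautomer)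
Conditions: LiCl (5 equiv), DMSO, 100–120 °C; cold 0.5 M HCl
Reagents that add atoms: none
Why: Krapcho-type SN2 demethylation of a vinylogous methyl ester by chloride is the usual late unmasking in polyprenylated acylphloroglucinol chemistry: attack is at the open O–CH3 carbon and not at crowded C3, the leaving group is the enolate of a strong vinylogous acid, and neither acid (chroman formation with prenyl) nor a hard nucleophile (loss of the C4 acyl group) is present.

Step 11
Reactants: 20 phloroglucinol; 2 isobutyryl chloride
Product: 21 2-methyl-1-(2,4,6-trihydroxyphenyl)propan-1-one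
Conditions: AlCl3 (3.5 equiv), CH2Cl2–MeNO2, 40 °C; ice/HCl
Reagents that add atoms: none
Why: Friedel–Crafts C-acylation of phloroglucinol stops after one acyl group because the chelated aryl ketone deactivates the ring.

Step 12
Reactants: 21 acylphloroglucinol; 7 prenyl bromide
Product: 22 2-methyl-1-[2,4,6-trihydroxy-3-prenylphenyl]propan-1-one
Conditions: KOH (1 equiv), H2O, 0 °C to rt; 7 (0.9 equiv)
Reagents that add atoms: none
Why: C-prenylation of the ambident acylphloroglucinolate is run in water, where hydrogen bonding to oxygen favours carbon attack; the two free ring positions are equivalent and a slight deficit of 7 limits double prenylation.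

Step 13
Reactants: 22 prenylated acylphloroglucinol
Product: 23 1-[3-(dimethylaminomethyl)-2,4,6-trihydroxy-5-prenylphenyl]-2-methylpropan-1-one
Conditions: CH2=NMe2+ I− (1.5 equiv), CH2Cl2, 0 °C to rt; aq. NaHCO3
Reagents that add atoms: N,N-dimethylmethyleneiminium iodide, C=[N+](C)C.[I-]
Why: This is a phenolic Mannich reaction with a preformed iminium salt at the single free ring position; keeping the iminium salt in excess prevents the Mannich base from alkylating unreacted 22, and storing the bridge carbon on ring A avoids the statistical homo-coupling that free formaldehyde would cause in step 14.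

Step 14
Reactants: 19 ring B trione; 23 ring A Mannich base
Product: 25 target (4S)-3,5-dihydroxy-4-isobutyryl-6-methyl-4-prenyl-2-{[2,4,6-trihydroxy-3-isobutyryl-5-prenylphenyl]methyl}cyclohexa-2,5-dien-1-one, via ring A ortho-quinone methide 24 (not isolated)
Conditions: 23 (1.1 equiv), 1,4-dioxane, 70 °C, N2 stream; cold 0.5 M HCl wash
Reagents that add atoms: none
Why: Thermal loss of dimethylamine from the zwitterionic Mannich base gives ortho-quinone methide 24, which is taken up in a Michael addition by the strongly nucleophilic enol of 19 (known alkylation of 1,3-dicarbonyl compounds by phenolic Mannich bases); C2 wins over C6 because it is unsubstituted and its adduct can re-enolise whereas a C6 adduct can only revert, and C4 is not touched.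

Compound list
1 | Meldrum's acid (2,2-dimethyl-1,3-dioxane-4,6-dione) | CC1(C)OC(=O)CC(=O)O1 | starting material
2 | isobutyryl chloride | CC(C)C(=O)Cl | starting material
3 | 5-(1-hydroxy-2-methylpropylidene)-2,2-dimethyl-1,3-dioxane-4,6-dione | CC(C)C(O)=C1C(=O)OC(C)(C)OC1=O | intermediate
4 | 2,2,2-trifluoroethanol | OCC(F)(F)F | starting material
5 | isobutyrylketene (4-methylpent-1-ene-1,3-dione) | CC(C)C(=O)C=C=O | intermediate
6 | 2,2,2-trifluoroethyl 4-methyl-3-oxopentanoate | CC(C)C(=O)CC(=O)OCC(F)(F)F | intermediate
7 | prenyl bromide (1-bromo-3-methylbut-2-ene) | CC(C)=CCBr | starting material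
8 | 2,2,2-trifluoroethyl 2-isobutyryl-5-methylhex-4-enoate, racemic | CC(C)=CCC(C(=O)C(C)C)C(=O)OCC(F)(F)F | intermediate
9 | methyl vinyl ketone | CC(=O)C=C | starting material
10 | 2,2,2-trifluoroethyl (2S)-2-isobutyryl-5-methyl-2-(3-oxobutyl)hex-4-enoate | FC(F)(F)COC(=O)[C@@](CC=C(C)C)(C(=O)C(C)C)CCC(C)=O | intermediate
11 | (4R)-4-isobutyryl-4-prenylcyclohexane-1,3-dione | O=C1CC(=O)[C@@](CC=C(C)C)(C(=O)C(C)C)CC1 | intermediate
12 | (4R)-4-isobutyryl-3-methoxy-4-prenylcyclohex-2-en-1-one | O=C1C=C(OC)[C@@](CC=C(C)C)(C(=O)C(C)C)CC1 | intermediate
13 | (4S,6RS)-4-isobutyryl-3-methoxy-6-methyl-4-prenylcyclohex-2-en-1-one | O=C1C=C(OC)[C@@](CC=C(C)C)(C(=O)C(C)C)CC1C | intermediate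
14 | trimethylsilyl dienol ether of 13 (C1–OSiMe3, C1=C6 and C2=C3 double bonds, C4 unchanged) | C1=C(OC)[C@@](CC=C(C)C)(C(=O)C(C)C)CC(C)=C1O[Si](C)(C)C | intermediate
15 | (4S)-4-isobutyryl-3-methoxy-6-methyl-4-prenylcyclohexa-2,5-dien-1-one | O=C1C=C(OC)[C@@](CC=C(C)C)(C(=O)C(C)C)C=C1C | intermediate
16 | (4S)-4-isobutyryl-3-methoxy-6-methyl-5-(pinacolatoboryl)-4-prenylcyclohex-2-en-1-one, mixture at C5 and C6 | O=C1C=C(OC)[C@@](CC=C(C)C)(C(=O)C(C)C)C(B2OC(C)(C)C(C)(C)O2)C1C | intermediate
17 | (4S)-5-hydroxy-4-isobutyryl-3-methoxy-6-methyl-4-prenylcyclohex-2-en-1-one, mixture at C5 and C6 | O=C1C=C(OC)[C@@](CC=C(C)C)(C(=O)C(C)C)C(O)C1C | intermediate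
18 | (4S)-5-hydroxy-4-isobutyryl-3-methoxy-6-methyl-4-prenylcyclohexa-2,5-dien-1-one | O=C1C=C(OC)[C@@](CC=C(C)C)(C(=O)C(C)C)C(O)=C1C | intermediate
19 | (4R)-3,5-dihydroxy-4-isobutyryl-6-methyl-4-prenylcyclohexa-2,5-dien-1-one | O=C1C=C(O)[C@@](CC=C(C)C)(C(=O)C(C)C)C(O)=C1C | intermediate
20 | phloroglucinol | Oc1cc(O)cc(O)c1 | starting material
21 | 2-methyl-1-(2,4,6-trihydroxyphenyl)propan-1-one | CC(C)C(=O)c1c(O)cc(O)cc1O | intermediate
22 | 2-methyl-1-[2,4,6-trihydroxy-3-prenylphenyl]propan-1-one | CC(C)=CCc1c(O)cc(O)c(C(=O)C(C)C)c1O | intermediate
23 | 1-[3-(dimethylaminomethyl)-2,4,6-trihydroxy-5-prenylphenyl]-2-methylpropan-1-one | CC(C)=CCc1c(O)c(CN(C)C)c(O)c(C(=O)C(C)C)c1O | intermediate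
24 | ring A ortho-quinone methide (3,5-dihydroxy-4-isobutyryl-6-methylidene-2-prenylcyclohexa-2,4-dien-1-one) | C=C1C(=O)C(CC=C(C)C)=C(O)C(C(=O)C(C)C)=C1O | intermediate
25 | CNP0191741.1, (4S) at C4 of ring B | CC(C)=CCc1c(O)c(CC2=C(O)[C@@](CC=C(C)C)(C(=O)C(C)C)C(O)=C(C)C2=O)c(O)c(C(=O)C(C)C)c1O | target

Total step count: 14. Longest linear sequence: 11 (steps 1–10 and 14). Ring A is made in three parallel steps (11–13).

Steps most likely to fail

Step 4. The acyclic, doubly branched donor may turn over slowly. It can also populate two enolate geometries, which would erode facial discrimination. Enantiopurity could be lost further by retro-Michael reaction and re-addition if some internal ketone enolate forms during the base stage. Fallback, from 8 and 9: the addition is run with catalytic DBU in MeCN to the racemic Michael adduct F1, which LiN(SiMe3)2 closes to the racemic dione F2. This dione is about as acidic as a carboxylic acid and is resolved by fractional crystallisation with 1-phenylethylamine, whose enantiomer is chosen so that the (R)-dione separates as the 1-phenylethylammonium salt F3. Acidification rejoins the route at 11.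

Step 8. Attack at the neopentyl C5 of an alpha-methyl enone may be sluggish. Alkoxide could remove the C4 acyl group with aromatisation. The carbinol could ring-open by retro-aldol cleavage of C4–C5 during the mildly basic oxidation. Fallback, from 15: Weitz–Scheffer epoxidation (tBuOOH, DBU, CH2Cl2) delivers oxygen with a small nucleophile and gives the 5,6-epoxy ketone F4. SmI2 in THF–MeOH at −78 °C then cleaves its C6–O bond reductively, so that the carbinol appears cold and protonated, rejoining the route at 17. An epoxide-to-diketone isomerisation with Pd(PPh3)4 is deliberately not used. The C4–prenyl bond of 18 is allylic to a carbon whose anion is an aromatic phenolate, so hot phosphine-ligated zerovalent palladium could ionise it and scramble C4.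

Step 5. O-methylation has no inherent regiocontrol, so material is diverted into the unwanted enol ether and has to be recycled. Fallback, from 11: HC(OMe)3, MeOH and catalytic TsOH give, by attack of methanol at the unhindered C1, the C1 methyl enol ether F5. Me3OBF4 in CH2Cl2 methylates its vinylogous ester carbonyl oxygen to the 1,3-dimethoxycyclohexenylium tetrafluoroborate F6. On quenching into cold aqueous NaHCO3, water again attacks the unhindered C1 and methanol is lost there. This leaves the C3–OMe isomer and rejoins the route at 12.

Further compounds
F1 | step 4 | racemic 2,2,2-trifluoroethyl 2-isobutyryl-5-methyl-2-(3-oxobutyl)hex-4-enoate | FC(F)(F)COC(=O)C(CC=C(C)C)(C(=O)C(C)C)CCC(C)=O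
F2 | step 4 | racemic 4-isobutyryl-4-prenylcyclohexane-1,3-dione | O=C1CC(=O)C(CC=C(C)C)(C(=O)C(C)C)CC1
F3 | step 4 | 1-phenylethylammonium enolate of (4R)-4-isobutyryl-4-prenylcyclohexane-1,3-dione, hand of the amine not drawn | O=C1C=C([O-])[C@@](CC=C(C)C)(C(=O)C(C)C)CC1.CC([NH3+])c1ccccc1
F4 | step 8 | (4S)-5,6-epoxy-4-isobutyryl-3-methoxy-6-methyl-4-prenylcyclohex-2-en-1-one, epoxide face unassigned | O=C1C=C(OC)[C@@](CC=C(C)C)(C(=O)C(C)C)C2OC12C
F5 | step 5 | C1 methyl enol ether, (6S)-6-isobutyryl-3-methoxy-6-prenylcyclohex-2-en-1-one | COC1=CC(=O)[C@@](CC=C(C)C)(C(=O)C(C)C)CC1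
F6 | step 5 | 4-isobutyryl-1,3-dimethoxy-4-prenylcyclohexenylium tetrafluoroborate | COC1=CC(=[O+]C)[C@@](CC=C(C)C)(C(=O)C(C)C)CC1.F[B-](F)(F)F
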